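**Plan**
- Retrosynthesis: the two C2–Br bonds are removed first and the catechols are masked as cyclic carbonates. Then C3–C4 and C5–C6 are cut in each ring, and last one C7–O bond of the central ether.
- Enabling feature (C1 bears benzylic C7, C2/C3 bear Br, C4/C5 bear OH, C6 bears H): the adjacent C4–C5 pair with both oxygens is vinylene carbonate. C6–C1–C2–C3 with C7 and the C3 bromine is a 5-bromo-3-furylmethyl unit whose ring oxygen can leave as water, so each benzene ring is a furan Diels–Alder adduct minus H2O.
- Forward, chain first: 5-bromofuran-3-carboxylic acid is reduced, part of the alcohol becomes the bromide, and a Williamson coupling builds C7–O–C7' before any benzene ring exists.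
- Forward, rings second: both benzene rings arise together by two-directional [4+2] addition of two molecules of vinylene carbonate (one per furan ring) and dehydrative aromatisation. Carbonate hydrolysis and bromination at C2 and C2' finish the synthesis.
- Stereochemistry: the target has no stereocentre. The eight centres of the double cycloadduct are transient and are erased on aromatisation, so nothing has to be controlled.

Key step: step 4

Remark on the chemistry: the target SMILES carries no stereodescriptor and the molecule is achiral, so "single enantiomer" is taken to mean the one constitution drawn. The ring numbering C1–C7 defined above is used throughout.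

**Step 1**
Reactants: 1 5-bromofuran-3-carboxylic acid
Product: 2 (5-bromofuran-3-yl)methanol
Conditions: BH3·THF, THF, 0 °C → rt; aqueous work-up
Reagents that add atoms: none
Why: Borane reduction of a carboxylic acid: BH3 reduces the acid rapidly through the acyloxyborane and, unlike LiAlH4, should leave the C–Br bond and the furan ring alone.

**Step 2**
Reactants: 2 (5-bromofuran-3-yl)methanol (about half of the material)
Product: 3 2-bromo-4-(bromomethyl)furan
Conditions: CBr4, PPh3, CH2Cl2, 0 °C; pentane trituration, short silica plug, used at once
Reagents that add atoms: carbon tetrabromide, BrC(Br)(Br)Br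
Why: Appel reaction: the primary heterobenzylic alcohol is displaced under neutral conditions through the alkoxyphosphonium bromide, which spares the acid-sensitive furan, and the electron-withdrawing ring bromine should make this furylmethyl bromide less prone to ionise than the parent.

**Step 3**
Reactants: 2 (5-bromofuran-3-yl)methanol; 3 2-bromo-4-(bromomethyl)furan
Product: 5 bis[(5-bromofuran-3-yl)methyl] ether, via sodium (5-bromofuran-3-yl)methanolate 4 (not isolated)
Conditions: 2, NaH, THF, 0 °C; then 3, Bu4NI (cat.), 0 °C → rt
Reagents that add atoms: none
Why: Williamson ether synthesis: the primary alkoxide attacks an unhindered heterobenzylic bromide by SN2 (iodide catalysis), no β-hydrogen is available for elimination, and the ring C–Br bonds are inert to alkoxide at this temperature.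

**Step 4**
Reactants: 5 bis[(5-bromofuran-3-yl)methyl] ether; 6 vinylene carbonate (two molecules are built in per molecule of 5, one at each furan ring)
Product: 9 bis[(7-bromo-2-oxo-1,3-benzodioxol-5-yl)methyl] ether, via double cycloadduct bis[(1-bromo-4-oxo-3,5,10-trioxatricyclo[5.2.1.0^2,6]dec-8-en-8-yl)methyl] ether 7 (not isolated), via ring-opened bis[(4-acetoxy-7-bromo-2-oxo-3a,4-dihydro-1,3-benzodioxol-5-yl)methyl] ether 8 (not isolated)
Conditions: (i) 6 (neat, ca. 20 equiv, of which 2 equiv are consumed), BHT (cat.), 2,6-di-tert-butylpyridine (cat.), sealed tube, 115 °C; excess 6 distilled off in vacuo; (ii) Ac2O (excess, 2 equiv consumed), MsOH, CH2Cl2, 0 → 40 °C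
Reagents that add atoms: vinylene carbonate (second molecule of 6 for the second furan ring), O=C1OC=CO1; acetic anhydride (acetyl groups of intermediate 8 only), CC(=O)OC(C)=O
Why: Proposed new method: each of the two 2-bromofuran rings of 5 takes up one molecule of 6 across its two α-carbons in a concerted, suprafacial thermal [4π+2π] cycloaddition that forms C3–C4 and C5–C6, the dienophile serving as solvent to drive the reversible addition at both ends and the α-halogen making the addition more exergonic than with furan itself. In the second stage MsOH/Ac2O acylates the bridge oxygen of 7, the C3–O bond ionises to an allyl cation shared by C3 and the tertiary C1, loss of C4–H gives dienyl acetate 8, and ionisation of its allylic C6 acetate to the cyclohexadienyl cation followed by loss of C5–H gives the arene, so that each ring loses the elements of water, which Ac2O binds before it can open the carbonate. The closest known reaction types are the thermal Diels–Alder addition of furan to vinylene carbonate and the MsOH/Ac2O dehydrative aromatisation of furan–maleic anhydride adducts, and what is new is their union on a 1-bromo-7-oxanorbornene that carries two oxygen substituents. Each of the two six-membered rings is closed by an intermolecular [4+2] cycloaddition (two σ-bonds at once, no chain cyclisation) and turns into a benzene ring by extrusion of the oxygen bridge. The eight stereocentres of 7 form as an endo/exo mixture under no more control than the cis ring fusion set by the suprafacial addition, which is harmless because all of them are sp2 carbons in 9, and the symmetric dienophile raises no question of regiochemistry. The selectivity needed is cleavage of the bridge at C3–O (bromine kept, water lost) and not at C6–O (a gem-bromohydrin that would collapse with loss of HBr), and the substrate secures it through the tertiary allyl terminus C1 and lone-pair donation from bromine, while direct ionisation of the bridgehead bromide is barred since the resulting oxocarbenium ion would be anti-Bredt; the electron-poor aryl carbonate then shields the benzylic ether of 9 from the acid.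

**Step 5**
Reactants: 9 bis[(7-bromo-2-oxo-1,3-benzodioxol-5-yl)methyl] ether
Product: 10 bis(3-bromo-4,5-dihydroxybenzyl) ether
Conditions: THF–H2O 4:1 (degassed), imidazole (10 mol %), Ar, rt
Reagents that add atoms: none
Why: Hydrolysis of an activated aryl carbonate by acyl–oxygen cleavage and decarboxylation (imidazole catalysis): the strained five-membered diaryl carbonate reacts at neutral pH, both aryl oxygens stay on the ring while the oxygen of water leaves in CO2, and neither quinone-methide fragmentation of the 4-hydroxybenzyl ether nor catechol autoxidation (air excluded) should set in.

**Step 6**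
Reactants: 10 bis(3-bromo-4,5-dihydroxybenzyl) ether
Product: 11 bis(2,3-dibromo-4,5-dihydroxybenzyl) ether
Conditions: NBS (2.05 equiv, one per ring), MeCN, −30 → 0 °C, dark, Ar; alcohol-free work-up
Reagents that add atoms: N-bromosuccinimide, O=C1CCC(=O)N1Br
Why: Electrophilic aromatic bromination of a phenol with NBS in MeCN: C2 is para to C5–OH and is the site taken in the bromination of 5-bromovanillin and of 3-bromo-4,5-dihydroxybenzaldehyde, C1 (para to C4–OH) is blocked, and NBS gives succinimide in place of HBr so that the acid-labile benzylic ether should survive.

**Compound list**
1 | 5-bromofuran-3-carboxylic acid | OC(=O)c1coc(Br)c1 | starting material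
2 | (5-bromofuran-3-yl)methanol | OCc1coc(Br)c1 | intermediate
3 | 2-bromo-4-(bromomethyl)furan | BrCc1coc(Br)c1 | intermediate
4 | sodium (5-bromofuran-3-yl)methanolate (not isolated) | [Na+].[O-]Cc1coc(Br)c1 | intermediate
5 | bis[(5-bromofuran-3-yl)methyl] ether | Brc1cc(COCc2coc(Br)c2)co1 | intermediate
6 | vinylene carbonate (1,3-dioxol-2-one) | O=C1OC=CO1 | starting material
7 | bis[(1-bromo-4-oxo-3,5,10-trioxatricyclo[5.2.1.0^2,6]dec-8-en-8-yl)methyl] ether; each unit is a 1-bromo-7-oxanorbornene cis-fused to the cyclic carbonate; endo/exo diastereomer mixture, so no descriptors are given (not isolated) | O=C1OC2C(O1)C1(Br)C=C(COCC3=CC4(Br)OC3C3OC(=O)OC34)C2O1 | intermediate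
8 | bis[(4-acetoxy-7-bromo-2-oxo-3a,4-dihydro-1,3-benzodioxol-5-yl)methyl] ether; diastereomer mixture, so no descriptors are given (not isolated) | CC(=O)OC1C2OC(=O)OC2=C(Br)C=C1COCC1=CC(Br)=C2OC(=O)OC2C1OC(C)=O | intermediate
9 | bis[(7-bromo-2-oxo-1,3-benzodioxol-5-yl)methyl] ether | O=C1Oc2cc(COCc3cc(Br)c4OC(=O)Oc4c3)cc(Br)c2O1 | intermediate
10 | bis(3-bromo-4,5-dihydroxybenzyl) ether | Oc1cc(COCc2cc(O)c(O)c(Br)c2)cc(Br)c1O | intermediate
11 | bis(2,3-dibromo-4,5-dihydroxybenzyl) ether (achiral) | Oc1cc(COCc2cc(O)c(O)c(Br)c2Br)c(Br)c(Br)c1O | target

**Total step count:** 6. **Longest linear sequence:** 6 (steps 1 → 2 → 3 → 4 → 5 → 6).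

**Steps most likely to fail**

Step 4.
- What may go wrong: the reversible addition may stay incomplete at one or both furan rings while the bromofuran decays thermally. The bridge may open on the C6 side with loss of HBr. The central ether may suffer acetolysis.
- Fallback: this uses known chemistry only and takes the benzene rings from the aromatic pool, so it has no branching point among 1–8. It sets out from commercial 3-bromo-4,5-dihydroxybenzaldehyde F1 (in place of 1 and 6) and comes back to the route at 9. The catechol of F1 is closed with 1,1'-carbonyldiimidazole in THF (0 °C → rt) to 7-bromo-2-oxo-1,3-benzodioxole-5-carbaldehyde F2. Reductive homo-etherification of F2 with Et3SiH and catalytic BiBr3 in MeCN then joins two aldehyde molecules through the silyl ether and the oxocarbenium ion to give 9. The electron-poor aldehyde should resist over-reduction, and the carbonate is inert to the anhydrous Lewis acid.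

Step 6.
- What may go wrong: the catechol may be oxidised to the o-quinone. Ipso attack at C1 may expel the benzylic carbon. The 4-hydroxybenzyl ether may fragment by the quinone-methide path. Some bromination may occur at C6.
- Fallback: the fallback sets out from 9 and comes back at 11, with the last two operations inverted so that no free phenol meets the brominating agent. Compound 9 is brominated with NBS in TFA–conc. H2SO4, conditions suited to deactivated arenes. The fused five-membered ring directs to the β-position para to the C5 oxygen, which should give bis[(6,7-dibromo-2-oxo-1,3-benzodioxol-5-yl)methyl] ether F3. F3 is then hydrolysed under the conditions of step 5 to 11.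

Step 2.
- What may go wrong: the furylmethyl bromide may ionise and polymerise on concentration or on silica, which erodes material before the coupling.
- Fallback: the fallback sets out from 2 and comes back at 5 without any furylmethyl halide. Oxidation of 2 with activated MnO2 in CH2Cl2 gives 5-bromofuran-3-carbaldehyde F4. Reductive homo-etherification of F4 (Et3SiH, BiBr3 cat., MeCN, 0 °C) gives the symmetric ether 5 directly and also replaces step 3.

**Further compounds**
F1 | step 4 | 3-bromo-4,5-dihydroxybenzaldehyde | O=Cc1cc(O)c(O)c(Br)c1
F2 | step 4 | 7-bromo-2-oxo-1,3-benzodioxole-5-carbaldehyde | O=Cc1cc(Br)c2OC(=O)Oc2c1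
F3 | step 6 | bis[(6,7-dibromo-2-oxo-1,3-benzodioxol-5-yl)methyl] ether | O=C1Oc2cc(COCc3cc4OC(=O)Oc4c(Br)c3Br)c(Br)c(Br)c2O1
F4 | step 2 | 5-bromofuran-3-carbaldehyde | O=Cc1coc(Br)c1
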